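Numbering used throughout (thymol-type): C8 is the fully substituted oxirane carbon, C9 the oxirane CH2, C10 the CH2 that carries the (E)-ester. "Angeloyl" is (2Z)-2-methylbut-2-enoyl and "tigloyl" is (2E)-2-methylbut-2-enoyl.

## The problem

1. Target 13 is a 2-acyloxy-5-methoxy-4-methylphenyl arene whose only stereocentre, C8, is fully substituted. C8 is benzylic, is one carbon of a terminal oxirane (C8–O–C9) and carries the acyloxymethyl arm C10. The given SMILES corresponds to (R) at C8, with the Z ester on the phenol and the E ester on the C10 oxygen.
2. No second stereocentre can relay configuration, so (R) must come from a reagent or catalyst. The usual way to make such a centre is face-selective oxygen transfer to a 1,1-disubstituted 2-arylalkene, which is the least selective alkene class, here with an ortho-substituted aryl twisted out of the alkene plane.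
3. Two isomeric C5 acyl groups must go to defined oxygens. The Z group isomerizes to E under nucleophilic catalysis, heat or acid, and as an aryl ester it is also an acyl donor.
4. The oxirane is tertiary and benzylic, so acid opens it at C8 with loss of configuration. A free ortho-phenol or phenoxide would attack C9 (5-exo) to give a 2,3-dihydrobenzofuran-3-ol, so the phenol must be acylated before C9 becomes electrophilic.
5. A C8 alkoxide next to the aryl ester can take the acyl group through a six-membered transition state, so the order of the last steps matters.
6. The enabling feature is that C8 carries two one-carbon oxygenated arms, C9 and C10. If C9 and C10 share one oxygen, the atoms C8, C9, O and C10 form an oxetane ring with a mirror plane through the aryl ipso carbon, C8 and the ring oxygen. C8 is therefore stereogenic only because the two arms differ, and it can be set by telling two enantiotopic CH2 groups apart without forming or breaking any bond at C8.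

## Retrosynthesis

**13 ⇒ 12.** The O–C9 bond of the oxirane is cut, giving bromohydrin 12 (C8–OH, C9–Br). This cut leaves all four bonds at C8 intact, so the configuration of 12 passes unchanged into 13. Cutting both oxirane C–O bonds instead would put the stereo-creating step last, on the worst alkene class. The forward reaction is a 3-exo-tet closure that must outrun acyl shift from the phenol ester to the C8 alkoxide.

**12 ⇒ 10 + 11.** The acyl C–O bond at the C10 oxygen is cut, giving bromodiol 10 and tigloyl chloride 11. The primary/tertiary hydroxyl difference makes the acylation selective without protection, and the E acyl group is configurationally robust as an acid chloride. The precursor is five carbons smaller. The forward step must avoid nucleophilic acyl-transfer catalysts that would activate the aryl ester.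

**10 ⇒ 8 (via 9), the key disconnection.** The C9–Br bond is cut and C9 is rejoined to the oxygen on C10, which gives the achiral 3-aryl-3-silyloxyoxetane 8. This is preferred over desymmetrizing an open 2-arylglycerol, because one C–O cleavage sets C8, turns C9 into the electrophile and frees the C10 oxygen as the acylation site. Precursor 8 has no stereocentre, no halogen and no free hydroxyl, whereas 10 has three differentiated heteroatom arms on a configured carbon. The forward reaction needs a chiral catalyst to direct bromide to one enantiotopic ring CH2 and needs the uncatalysed background suppressed. For that reason the C8 oxygen is silylated, so that no HBr can form (bis-silyl ether 9 is the primary product).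

**8 ⇒ 6 + 7.** The phenol O–acyl bond is cut, giving phenol 6 and angelic anhydride 7. The phenol is acylated here, while the C8 oxygen is silylated (no acyl shift possible) and before any electrophilic carbon exists (no O-alkylation possible). The forward step must transfer the Z acyl group to a phenoxide without isomerization.

**6 ⇒ 2 + 3 (via 4 and 5).** The aryl–C8 bond is cut, giving the ortho-lithiated phenoxide 4 (from bromophenol 2) and oxetan-3-one 3. This joins the two halves at the fully substituted carbon while C8 is not yet stereogenic, so the hindered C–C bond carries no selectivity demand. Ketone 3 brings C8, C9, C10 and the bridging oxygen in one piece. Using dianion 4 saves a phenol protecting group. Both alkoxides are silylated in the flask (5) and the labile aryl silyl ether is cleaved on work-up.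

**2 ⇒ 1.** The C–Br bond is cut, giving 4-methoxy-3-methylphenol 1. Bromination must go ortho to the hydroxyl and para to the methyl group.

## Roads not taken

**Alternative 1:** (the most obvious) Both oxirane C–O bonds are cut, giving the 2-arylallyl alcohol A1 with the aryl angelate in place. Sharpless asymmetric epoxidation (Ti(OiPr)4, a dialkyl tartrate, t-BuOOH) would give epoxy alcohol A2, and acylation with 11 would give 13.
- A1 must itself be assembled from 2 by protection, cross-coupling with a 2-metallated allyl alcohol equivalent, deprotection and acylation, which is longer than the two steps from 2 to 8.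
- C8 would be set by face selection at a 1,1-disubstituted alkene bearing a twisted ortho-substituted aryl.
- A2 is a tertiary benzylic epoxy alcohol formed in the presence of a Lewis acidic titanium alkoxide and alkoxide nucleophiles, the epoxy alcohol class most prone to opening in situ.
- Ti(OiPr)4 is also a transesterification catalyst for the aryl angelate.
- The chosen plan never exposes the oxirane to a Lewis acid and never attacks a trigonal C8.

**Alternative 2:** The C8–C9 and O–C9 bonds are cut, giving the α-acyloxy aryl ketone A3. The key step would be a catalytic asymmetric Corey–Chaykovsky methylene transfer from a sulfoxonium ylide with a chiral LaLi3(binaphthoxide)3 catalyst.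
- The catalyst would have to tell an ortho-substituted aryl from a CH2O-acyl group, not from a methyl group as in its known ketone substrates.
- The ylide is a base and a nucleophile. A3 has an acidic CH2 between the ketone and the acyloxy group, an aryl ester that ylides acylate, and two enoates that ylides cyclopropanate.
- A3 also needs an α-oxygenation sequence on an acetophenone. The oxetane route has no carbanion in the presence of any ester.

**Alternative 3:** The latent symmetry is kept but an enzyme is used. A halohydrin dehalogenase would close one of the two enantiotopic chloromethyl arms of the prochiral dichloro alcohol A4 (aryllithium plus 1,3-dichloroacetone, phenol as benzyl ether) to the (chloromethyl)oxirane A5. Tiglate would then displace the chloride.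
- These enzymes have a small active site fitted to short haloalcohols, and a trisubstituted aryl on the carbinol carbon is unlikely to be accepted.
- The remaining chloride is neopentyl-like. Carboxylate can displace it directly or open the oxirane at CH2 and re-close on the chloride, and the two paths give opposite enantiomers, so configuration can erode.
- The aqueous medium excludes the aryl angelate, so a phenol protecting group has to be removed next to the finished oxirane.
- The oxetane opening gives two different arms (Br and OH) in one step, which removes this ambiguity.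

Key step: step 4

## Route

Assumption: the sense of induction of the squaramide catalyst on 8 cannot be predicted with confidence; the catalyst enantiomer that gives (S)-9 is taken to be chosen in a trial run, both enantiomers being accessible. Compounds 1, 3, 7 and 11 are taken as purchasable.

Step 1
Reactants: 1 4-methoxy-3-methylphenol
Product: 2 2-bromo-4-methoxy-5-methylphenol
Conditions: NBS (1.0 equiv), MeCN, −20 → 0 °C
Reagents that add atoms: N-bromosuccinimide, O=C1CCC(=O)N1Br
Why: Electrophilic aromatic bromination directed by the hydroxyl group; of its two ortho positions only the one para to the methyl group is unflanked, the other lies between OH and CH3, and the remaining free position is activated only by the weaker methoxy group.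

Step 2
Reactants: 2 2-bromo-4-methoxy-5-methylphenol; 3 oxetan-3-one
Product: 6 4-methoxy-5-methyl-2-[3-(trimethylsilyloxy)oxetan-3-yl]phenol, via dilithiated phenoxide 4 (not isolated), via bis(trimethylsilyl) ether 5 (not isolated)
Conditions: n-BuLi (2.2 equiv), THF, −78 → 0 °C; 3, −78 °C; Me3SiCl (3 equiv), −78 °C → rt; aq NaHCO3; MeOH, 0 °C
Reagents that add atoms: chlorotrimethylsilane, C[Si](C)(C)Cl
Why: Deprotonation and bromine–lithium exchange give the ortho-lithiated lithium phenoxide, which should add 1,2 to the strained, poorly enolizable ketone. Both lithium alkoxides are silylated in the flask and the aryl silyl ether, far more labile than the tertiary alkyl one, is methanolysed on work-up. No stereocentre arises because C8 carries two identical ring CH2 arms.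

Step 3
Reactants: 6 4-methoxy-5-methyl-2-[3-(trimethylsilyloxy)oxetan-3-yl]phenol; 7 angelic anhydride [(2Z)-2-methylbut-2-enoic anhydride]
Product: 8 4-methoxy-5-methyl-2-[3-(trimethylsilyloxy)oxetan-3-yl]phenyl (2Z)-2-methylbut-2-enoate
Conditions: 7 (1.3 equiv), Cs2CO3 (1.5 equiv), MeCN, 0 °C → rt
Reagents that add atoms: none
Why: O-Acylation of a phenoxide by an anhydride without nucleophilic catalyst or heat, the conditions under which a Z-2-methylbut-2-enoyl group is transferred without isomerization to E. The C8 oxygen is silylated, so neither a second acylation nor an acyl shift is possible.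

Step 4
Reactants: 8 4-methoxy-5-methyl-2-[3-(trimethylsilyloxy)oxetan-3-yl]phenyl (2Z)-2-methylbut-2-enoate
Product: 10 2-[(2S)-1-bromo-2,3-dihydroxypropan-2-yl]-4-methoxy-5-methylphenyl (2Z)-2-methylbut-2-enoate, via bromohydrin bis(trimethylsilyl) ether 9 (not isolated)
Conditions: Me3SiBr (1.5 equiv), chiral squaramide hydrogen-bond donor (N-aryl squaramide of a tert-leucine 2-arylpyrrolidine amide, 10 mol %), t-BuOMe, −78 → −40 °C; then citric acid, MeOH, 0 °C
Reagents that add atoms: bromotrimethylsilane, C[Si](C)(C)Br
Why: The silyl bromide silylates the oxetane oxygen reversibly while the squaramide holds the bromide through its two N–H bonds, giving a chiral ion pair of a silyloxetanium cation and catalyst-bound bromide; the bound bromide then attacks one of the two enantiotopic ring CH2 groups in an SN2 step that breaks the C–O bond and releases about 25 kcal/mol of ring strain, which makes it irreversible. The closest known reaction type is the squaramide-catalysed enantioselective addition of Me3SiBr to 3-substituted and 3,3-disubstituted oxetanes, of which 8 is a new 3-aryl-3-silyloxy member. No ring is closed; the four-membered ring is opened by attack on a ring carbon with the ring oxygen as leaving group. C8 is not a reacting atom: it becomes stereogenic because the attacked methylene becomes CH2Br (C9) and the other stays CH2O (C10), and the choice is made only by the catalyst, whose aryl pocket must tell the flat, twisted aryl group from the trimethylsilyloxy group on C8. The step needs enantiotopic-group selectivity and no uncatalysed background: the C8 oxygen is silylated beforehand so that no HBr forms, the reaction is run cold in an ether solvent, and the aryl ester, the aryl methyl ether and the trisubstituted enoate should be inert to the silyl bromide under these conditions. Methanolysis with citric acid then removes both trimethylsilyl groups without touching C8 and should give the (S)-bromodiol.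

Step 5
Reactants: 10 2-[(2S)-1-bromo-2,3-dihydroxypropan-2-yl]-4-methoxy-5-methylphenyl (2Z)-2-methylbut-2-enoate; 11 tigloyl chloride [(2E)-2-methylbut-2-enoyl chloride]
Product: 12 (2S)-3-bromo-2-hydroxy-2-{5-methoxy-4-methyl-2-[(2Z)-2-methylbut-2-enoyloxy]phenyl}propyl (2E)-2-methylbut-2-enoate
Conditions: 11 (1.1 equiv), pyridine (3 equiv), CH2Cl2, −20 → 0 °C
Reagents that add atoms: none
Why: Chemoselective acylation of the primary hydroxyl beside a hindered tertiary benzylic one. No 4-(dimethylamino)pyridine is used, so the aryl ester is not turned into an acyl donor, and pyridine is too weak a base to start oxirane closure in the presence of its hydrochloride; C8 is untouched.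

Step 6
Reactants: 12 (2S)-3-bromo-2-hydroxy-2-{5-methoxy-4-methyl-2-[(2Z)-2-methylbut-2-enoyloxy]phenyl}propyl (2E)-2-methylbut-2-enoate
Product: 13 [(2R)-2-{5-methoxy-4-methyl-2-[(2Z)-2-methylbut-2-enoyloxy]phenyl}oxiran-2-yl]methyl (2E)-2-methylbut-2-enoate
Conditions: Cs2CO3 (1.5 equiv), MeCN, 0 °C
Reagents that add atoms: none
Why: Intramolecular Williamson etherification (3-exo-tet) of the C8 alkoxide on the primary bromide C9, among the fastest ring closures and expected to outrun acyl transfer from the hindered, conjugated aryl ester. C8 is not a reacting centre, so its configuration is retained; the descriptor changes from S to R only because the ranking of the two arms changes.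

## Compound list

1 | 4-methoxy-3-methylphenol | Oc1cc(C)c(OC)cc1 | starting material
2 | 2-bromo-4-methoxy-5-methylphenol | Oc1cc(C)c(OC)cc1Br | intermediate
3 | oxetan-3-one | O=C1COC1 | starting material
4 | lithium 2-lithio-4-methoxy-5-methylphenoxide | [Li]Oc1cc(C)c(OC)cc1[Li] | intermediate (not isolated)
5 | trimethyl{4-methoxy-5-methyl-2-[3-(trimethylsilyloxy)oxetan-3-yl]phenoxy}silane | C[Si](C)(C)Oc1cc(C)c(OC)cc1C1(O[Si](C)(C)C)COC1 | intermediate (not isolated)
6 | 4-methoxy-5-methyl-2-[3-(trimethylsilyloxy)oxetan-3-yl]phenol | Oc1cc(C)c(OC)cc1C1(O[Si](C)(C)C)COC1 | intermediate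
7 | angelic anhydride, (2Z)-2-methylbut-2-enoic anhydride | C/C=C(/C)C(=O)OC(=O)/C(C)=C\C | starting material
8 | 4-methoxy-5-methyl-2-[3-(trimethylsilyloxy)oxetan-3-yl]phenyl (2Z)-2-methylbut-2-enoate | C/C=C(/C)C(=O)Oc1cc(C)c(OC)cc1C1(O[Si](C)(C)C)COC1 | intermediate
9 | 2-[(2S)-1-bromo-2,3-bis(trimethylsilyloxy)propan-2-yl]-4-methoxy-5-methylphenyl (2Z)-2-methylbut-2-enoate | C/C=C(/C)C(=O)Oc1cc(C)c(OC)cc1[C@](O[Si](C)(C)C)(CO[Si](C)(C)C)CBr | intermediate (not isolated)
10 | 2-[(2S)-1-bromo-2,3-dihydroxypropan-2-yl]-4-methoxy-5-methylphenyl (2Z)-2-methylbut-2-enoate | C/C=C(/C)C(=O)Oc1cc(C)c(OC)cc1[C@](O)(CO)CBr | intermediate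
11 | tigloyl chloride, (2E)-2-methylbut-2-enoyl chloride | C/C=C(\C)C(Cl)=O | starting material
12 | (2S)-3-bromo-2-hydroxy-2-{5-methoxy-4-methyl-2-[(2Z)-2-methylbut-2-enoyloxy]phenyl}propyl (2E)-2-methylbut-2-enoate | C/C=C(/C)C(=O)Oc1cc(C)c(OC)cc1[C@](O)(COC(=O)/C(C)=C/C)CBr | intermediate
13 | [(2R)-2-{5-methoxy-4-methyl-2-[(2Z)-2-methylbut-2-enoyloxy]phenyl}oxiran-2-yl]methyl (2E)-2-methylbut-2-enoate | C/C=C(/C)C(=O)Oc1cc(C)c(OC)cc1[C@]1(COC(=O)/C(C)=C/C)CO1 | target

## Step count and least certain steps

Total: 6 steps. Longest linear sequence: 6 steps (1 → 2 → 6 → 8 → 10 → 12 → 13).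

**Step 4 (key step).** Three things may go wrong.
- The catalyst may discriminate poorly between the enantiotopic CH2 groups, because it must tell a twisted ortho-disubstituted aryl from a silyloxy group on a quaternary carbon.
- SN2 attack at a neopentyl-type methylene may be slow, so that an uncatalysed opening competes.
- The tertiary benzylic C–O bond may ionize under the silyl bromide.

A wrong sense of induction is answered by the other catalyst enantiomer. The fallback sets out from 2 and comes back at 12:
- Dianion 4, made from 2 as in step 2, is added to 2,2-dimethyl-1,3-dioxan-5-one and quenched with aqueous NH4Cl to give 5-(2-hydroxy-5-methoxy-4-methylphenyl)-2,2-dimethyl-1,3-dioxan-5-ol F1.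
- The phenol is acylated with 7 and Cs2CO3 to the aryl angelate F2.
- The acetonide is hydrolysed with aqueous acetic acid to the prochiral 2-arylglycerol F3.
- Monoacylation with 11 and Et3N under CuCl2 and a chiral 4-phenyl bis(oxazoline) ligand gives the (R)-diol monotiglate F4. Divalent copper chelates the tertiary and one primary hydroxyl and so singles out one enantiotopic CH2OH, a known desymmetrization of 2-substituted glycerols.
- An Appel reaction (CBr4, PPh3) on the remaining primary hydroxyl gives 12.

**Step 6.** The angeloyl group may shift from the phenol oxygen to the C8 alkoxide through a six-membered transition state, after which the phenoxide would alkylate at C9 and form a dihydrobenzofuran. The fallback removes the aryl ester from the closure. It sets out from 6 and comes back at 13: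
- 6 is O-allylated (allyl bromide, K2CO3, acetone) to the allyl ether F5.
- The ring opening and methanolysis of step 4 give the (S)-bromodiol F6.
- Acylation with 11 and pyridine gives the tiglate F7.
- Cs2CO3 in MeCN closes the (R)-oxirane F8.
- Pd(PPh3)4 (zerovalent palladium) and Bu3SnH cleave the allyl ether by hydrostannolysis to the tributylstannyl phenoxide F9, which is acylated in the same flask by 7 to give 13. The phenol oxygen is thus never a free phenoxide beside the oxirane.

**Step 2.** Bromine–lithium exchange on the lithium phenoxide may be incomplete, the dianion may be quenched by proton transfer, the hindered tertiary alkoxide may be silylated incompletely, or the tertiary silyl ether may be lost on work-up. The fallback sets out from 2 and comes back at 6: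
- 2 is benzylated (BnBr, K2CO3, DMF) to the benzyl ether F10.
- Bromine–lithium exchange (n-BuLi, THF, −78 °C) and addition to 3 give the oxetanol F11.
- Me3SiCl and imidazole give the silyl ether F12.
- Hydrogenolysis (H2, Pd/C, EtOAc) gives 6.

## Further compounds

F1 | step 4 | 5-(2-hydroxy-5-methoxy-4-methylphenyl)-2,2-dimethyl-1,3-dioxan-5-ol | CC1(C)OCC(O)(CO1)c1cc(OC)c(C)cc1O
F2 | step 4 | 2-(5-hydroxy-2,2-dimethyl-1,3-dioxan-5-yl)-4-methoxy-5-methylphenyl (2Z)-2-methylbut-2-enoate | C/C=C(/C)C(=O)Oc1cc(C)c(OC)cc1C1(O)COC(C)(C)OC1
F3 | step 4 | 4-methoxy-5-methyl-2-(1,2,3-trihydroxypropan-2-yl)phenyl (2Z)-2-methylbut-2-enoate | C/C=C(/C)C(=O)Oc1cc(C)c(OC)cc1C(O)(CO)CO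
F4 | step 4 | (2R)-2,3-dihydroxy-2-{5-methoxy-4-methyl-2-[(2Z)-2-methylbut-2-enoyloxy]phenyl}propyl (2E)-2-methylbut-2-enoate | C/C=C(/C)C(=O)Oc1cc(C)c(OC)cc1[C@](O)(COC(=O)/C(C)=C/C)CO
F5 | step 6 | trimethyl({3-[5-methoxy-4-methyl-2-(prop-2-en-1-yloxy)phenyl]oxetan-3-yl}oxy)silane | C=CCOc1cc(C)c(OC)cc1C1(O[Si](C)(C)C)COC1
F6 | step 6 | (2S)-3-bromo-2-[5-methoxy-4-methyl-2-(prop-2-en-1-yloxy)phenyl]propane-1,2-diol | C=CCOc1cc(C)c(OC)cc1[C@](O)(CO)CBr
F7 | step 6 | (2S)-3-bromo-2-hydroxy-2-[5-methoxy-4-methyl-2-(prop-2-en-1-yloxy)phenyl]propyl (2E)-2-methylbut-2-enoate | C=CCOc1cc(C)c(OC)cc1[C@](O)(COC(=O)/C(C)=C/C)CBr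
F8 | step 6 | {(2R)-2-[5-methoxy-4-methyl-2-(prop-2-en-1-yloxy)phenyl]oxiran-2-yl}methyl (2E)-2-methylbut-2-enoate | C=CCOc1cc(C)c(OC)cc1[C@]1(COC(=O)/C(C)=C/C)CO1
F9 | step 6 | {(2R)-2-[5-methoxy-4-methyl-2-(tributylstannyloxy)phenyl]oxiran-2-yl}methyl (2E)-2-methylbut-2-enoate | CCCC[Sn](CCCC)(CCCC)Oc1cc(C)c(OC)cc1[C@]1(COC(=O)/C(C)=C/C)CO1
F10 | step 2 | 1-(benzyloxy)-2-bromo-4-methoxy-5-methylbenzene | Brc1cc(OC)c(C)cc1OCc1ccccc1
F11 | step 2 | 3-[2-(benzyloxy)-5-methoxy-4-methylphenyl]oxetan-3-ol | OC1(COC1)c1cc(OC)c(C)cc1OCc1ccccc1
F12 | step 2 | ({3-[2-(benzyloxy)-5-methoxy-4-methylphenyl]oxetan-3-yl}oxy)trimethylsilane | C[Si](C)(C)OC1(COC1)c1cc(OC)c(C)cc1OCc1ccccc1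
A1 | alternative 1 | 2-(3-hydroxyprop-1-en-2-yl)-4-methoxy-5-methylphenyl (2Z)-2-methylbut-2-enoate | C/C=C(/C)C(=O)Oc1cc(C)c(OC)cc1C(=C)CO
A2 | alternative 1 | 2-[(2S)-2-(hydroxymethyl)oxiran-2-yl]-4-methoxy-5-methylphenyl (2Z)-2-methylbut-2-enoate | C/C=C(/C)C(=O)Oc1cc(C)c(OC)cc1[C@]1(CO)CO1
A3 | alternative 2 | 2-{5-methoxy-4-methyl-2-[(2Z)-2-methylbut-2-enoyloxy]phenyl}-2-oxoethyl (2E)-2-methylbut-2-enoate | C/C=C(/C)C(=O)Oc1cc(C)c(OC)cc1C(=O)COC(=O)/C(C)=C/C
A4 | alternative 3 | 2-[2-(benzyloxy)-5-methoxy-4-methylphenyl]-1,3-dichloropropan-2-ol | OC(CCl)(CCl)c1cc(OC)c(C)cc1OCc1ccccc1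
A5 | alternative 3 | (2R)-2-[2-(benzyloxy)-5-methoxy-4-methylphenyl]-2-(chloromethyl)oxirane | C(c1ccccc1)Oc1cc(C)c(OC)cc1[C@]1(CCl)CO1
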